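Plan
1. Retrosynthesis: re-mask O5 as its methyl ether and O2'/O3' as an isopropylidene ketal. Then cut C2–C1' (pyrone ring C to ring B), take C2 out of ring C (O1–C2 and C2=C3), and last cut C4–C4a.
2. Forward: ring A is bought complete and acylated at C4a with the C4–C3(OMe) unit. The flanked ortho ether is cleaved to free O1, a one-carbon reagent supplies C2 and closes ring C, ring B is joined last, and one unmasking step follows.
3. Enabling feature: in 3,5,7,8-tetramethoxychromone the only acidified C–H is C2–H of ring C. It lies between O1 and C3–OMe, it is vinylogous to the C4 carbonyl, and C3 is blocked.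
4. Direct zincation reverses the acceptor polarity of C2, so that two acceptor carbons (C2 and the C–I carbon of ring B) can be joined with all six oxygens already differentiated.
5. Stereochemistry: the target has no stereocentre and the C2–C1' axis rotates freely, so nothing has to be set.

Key step: step 5

Assumption: the target is achiral, so the request for a single enantiomer is met by the constitution alone.

Step 1
Reactants: 1 1,2,3,5-tetramethoxybenzene; 2 N,2-dimethoxy-N-methylacetamide
Product: 4 2-methoxy-1-(2,3,4,6-tetramethoxyphenyl)ethan-1-one, via aryllithium 3 (not isolated)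
Conditions: n-BuLi, THF, 0 °C; then 2, −78 °C → rt; 1 M aq HCl
Reagents that add atoms: none
Why: Directed ortho-metalation occurs at the C–H between two methoxy groups (both such sites are equivalent by symmetry), and the Weinreb ketone synthesis stops at the ketone; this avoids a Friedel–Crafts acylation with methoxyacetyl chloride, whose acylium ion loses CO.

Step 2
Reactants: 4 2-methoxy-1-(2,3,4,6-tetramethoxyphenyl)ethan-1-one
Product: 5 1-(2-hydroxy-3,4,6-trimethoxyphenyl)-2-methoxyethan-1-one
Conditions: BCl3 (1.1 equiv), CH2Cl2, −78 → 0 °C; then H2O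
Reagents that add atoms: none
Why: This is a chelation-directed aryl methyl ether cleavage ortho to a ketone, in which the 2-methoxy group, twisted out of plane between the acyl group and the 3-methoxy group, should be the more basic and more strained ortho ether and be cleaved first, as is the rule for acylated 1,2,3,5-tetramethoxybenzenes, while one equivalent at low temperature should spare the side-chain ether.

Step 3
Reactants: 5 1-(2-hydroxy-3,4,6-trimethoxyphenyl)-2-methoxyethan-1-one
Product: 7 3,5,7,8-tetramethoxy-4H-chromen-4-one, via 2-methoxy enaminone 6 (not isolated)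
Conditions: Me2NCH(OMe)2, PhMe, 100 °C; then AcOH, 80 °C
Reagents that add atoms: N,N-dimethylformamide dimethyl acetal, COC(OC)N(C)C
Why: Condensation at the activated CH2 gives the enaminone, and acid-promoted attack of the phenol oxygen on the enamine carbon with loss of dimethylamine closes ring C (the enaminone route to chromones, as used for isoflavones from 2-hydroxyaryl benzyl ketones).

Step 4
Reactants: 8 2,2-dimethyl-1,3-benzodioxole
Product: 10 4-iodo-2,2-dimethyl-1,3-benzodioxole, via 4-lithio acetonide 9 (not isolated)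
Conditions: n-BuLi, TMEDA, Et2O, 0 °C → rt; then I2, THF, −78 °C → rt
Reagents that add atoms: iodine, II
Why: Directed ortho-metalation next to the ketal oxygen followed by iodinolysis fixes the 1,2,3-pattern of ring B, which para-selective electrophilic substitution of a catechol ether cannot give, and the gem-dimethyl group leaves no acetal C–H to be metalated.

Step 5
Reactants: 7 3,5,7,8-tetramethoxy-4H-chromen-4-one; 10 4-iodo-2,2-dimethyl-1,3-benzodioxole
Product: 12 2-(2,2-dimethyl-1,3-benzodioxol-4-yl)-3,5,7,8-tetramethoxy-4H-chromen-4-one, via bis(chromon-2-yl)zinc 11 (not isolated)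
Conditions: TMP2Zn·2MgCl2·2LiCl (0.6 equiv), THF, 25 °C; then 10, Pd(OAc)2 (2 mol %), SPhos (4 mol %), 25 → 50 °C
Reagents that add atoms: none
Why: The hindered zinc amide removes C2–H of ring C, the only acidified sp2 C–H (σ-withdrawal by O1 and by the C3 methoxy oxygen, vinylogous activation by the C4 carbonyl once MgCl2/LiCl bind to it), so the natural acceptor carbon of the vinylogous ester becomes a donor held in a covalent C–Zn bond that neither opens the pyrone nor expels the 3-methoxy group. Pd(0) then inserts into the C–I bond of 10, zinc passes the chromonyl group to palladium, and reductive elimination forms C2–C1' (Negishi coupling). The closest known reaction type is the C2-zincation of chromones with TMP-zinc bases followed by Negishi arylation to flavones. No ring is closed and no stereocentre is formed. The step needs site selectivity for C2–H over C6–H (between the 5- and 7-methoxy groups) and freedom from amide addition at C2 and from acidic O–H: C3 is blocked by its methoxy group, a zinc amide does not metalate an unactivated anisole-type C–H at 25 °C, TMP is too bulky to add, and O5, O2' and O3' all carry carbon. The five-membered ketal pins the ortho oxygen of ring B back, which lowers the steric cost of reductive elimination at a carbon flanked on both sides.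

Step 6
Reactants: 12 2-(2,2-dimethyl-1,3-benzodioxol-4-yl)-3,5,7,8-tetramethoxy-4H-chromen-4-one
Product: 13 5,2',3'-trihydroxy-3,7,8-trimethoxyflavone
Conditions: BCl3 (4 equiv), CH2Cl2, −78 → 0 °C; then 2 M aq HCl, THF, 40 °C
Reagents that add atoms: none
Why: BCl3 bound at the C4 carbonyl cleaves the peri 5-methoxy group through a six-membered boron chelate (chelation-directed aryl methyl ether cleavage), the Lewis acid and the following aqueous acid hydrolyse the isopropylidene ketal, and the 3-, 7- and 8-methyl ethers, which lack such a six-ring chelate, should survive at or below 0 °C.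

Compound list
1 | 1,2,3,5-tetramethoxybenzene | COc1cc(OC)c(OC)c(OC)c1 | starting material
2 | N,2-dimethoxy-N-methylacetamide | COCC(=O)N(C)OC | starting material
3 | 2,3,4,6-tetramethoxyphenyllithium | [Li]c1c(OC)cc(OC)c(OC)c1OC | intermediate
4 | 2-methoxy-1-(2,3,4,6-tetramethoxyphenyl)ethan-1-one | COCC(=O)c1c(OC)cc(OC)c(OC)c1OC | intermediate
5 | 1-(2-hydroxy-3,4,6-trimethoxyphenyl)-2-methoxyethan-1-one | COCC(=O)c1c(OC)cc(OC)c(OC)c1O | intermediate
6 | (Z)-3-(dimethylamino)-1-(2-hydroxy-3,4,6-trimethoxyphenyl)-2-methoxyprop-2-en-1-one (geometry of no consequence) | CN(C)/C=C(\OC)C(=O)c1c(OC)cc(OC)c(OC)c1O | intermediate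
7 | 3,5,7,8-tetramethoxy-4H-chromen-4-one | COc1cc(OC)c2c(=O)c(OC)coc2c1OC | intermediate
8 | 2,2-dimethyl-1,3-benzodioxole | CC1(C)Oc2ccccc2O1 | starting material
9 | (2,2-dimethyl-1,3-benzodioxol-4-yl)lithium | [Li]c1cccc2c1OC(C)(C)O2 | intermediate
10 | 4-iodo-2,2-dimethyl-1,3-benzodioxole | CC1(C)Oc2cccc(I)c2O1 | intermediate
11 | bis(3,5,7,8-tetramethoxy-4-oxo-4H-chromen-2-yl)zinc | COc1cc(OC)c2c(=O)c(OC)c([Zn]c3oc4c(OC)c(OC)cc(OC)c4c(=O)c3OC)oc2c1OC | intermediate
12 | 2-(2,2-dimethyl-1,3-benzodioxol-4-yl)-3,5,7,8-tetramethoxy-4H-chromen-4-one | COc1cc(OC)c2c(=O)c(OC)c(-c3cccc4c3OC(C)(C)O4)oc2c1OC | intermediate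
13 | 5,2',3'-trihydroxy-3,7,8-trimethoxyflavone [2-(2,3-dihydroxyphenyl)-5-hydroxy-3,7,8-trimethoxy-4H-chromen-4-one] | COc1cc(O)c2c(=O)c(OC)c(-c3cccc(O)c3O)oc2c1OC | target

Total step count: 6. Longest linear sequence: 5 (steps 1, 2, 3, 5, 6).

Steps most likely to fail

1. Step 5.
- What may go wrong: deprotonation of C2–H in the very electron-rich chromone may be incomplete. Transmetallation and reductive elimination at a carbon flanked by O1 and the 3-methoxy group may also be slow, so that the zinc reagent is merely protonated on work-up.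
- Fallback: normal polarity plus re-oxidation replaces polarity reversal. It sets out from 7 and from 9 (made from 8 as in step 4) and returns at 12.
- 7 is O-silylated with TBSOTf (CH2Cl2, 0 °C) to 4-(tert-butyldimethylsilyloxy)-3,5,7,8-tetramethoxychromenylium triflate F1.
- 9 is transmetallated with ZnCl2 to (2,2-dimethyl-1,3-benzodioxol-4-yl)zinc chloride F2. This adds to C2 of F1 to give racemic tert-butyl{[2-(2,2-dimethyl-1,3-benzodioxol-4-yl)-3,5,7,8-tetramethoxy-2H-chromen-4-yl]oxy}dimethylsilane F3.
- DDQ abstracts the C2 hydride, and aqueous work-up removes silicon to give 12.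

2. Step 2.
- What may go wrong: the wrong ortho ether (O6 instead of O2) may be cleaved, which would divert the series into the 5,6,7-pattern. The side-chain methyl ether may also be lost through a five-ring chelate.
- Fallback: the 3-oxygen is introduced only after ring closure. It sets out from 1 and returns at 7.
- Friedel–Crafts acetylation of 1 (AcCl, AlCl3, Et2O), in which the flanked ortho ether is lost in the same operation, gives 1-(2-hydroxy-3,4,6-trimethoxyphenyl)ethan-1-one F4.
- DMF dimethyl acetal gives (E)-3-(dimethylamino)-1-(2-hydroxy-3,4,6-trimethoxyphenyl)prop-2-en-1-one F5, which HCl closes to 5,7,8-trimethoxy-4H-chromen-4-one F6.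
- Weitz–Scheffer epoxidation (H2O2, NaOH, 0 °C) gives racemic 2,3-epoxy-5,7,8-trimethoxychroman-4-one F7, which acid isomerises to 3-hydroxy-5,7,8-trimethoxy-4H-chromen-4-one F8.
- MeI/K2CO3 in acetone gives 7.

3. Step 6.
- What may go wrong: over-dealkylation is the main risk. The 3-methyl ether may be lost once boron is held at the freed 2'-oxygen, the hindered 8-methyl ether may also be lost, or the unmasking may be incomplete if the conditions are kept mild.
- Fallback: the Lewis-acid step is moved to the simple chromone and the end game becomes neutral or mildly acidic. It sets out from 7 and returns at 13.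
- 7 is demethylated at O5 with one equivalent of BCl3 to 5-hydroxy-3,7,8-trimethoxy-4H-chromen-4-one F9, which is benzylated (BnBr, K2CO3, DMF) to 5-(benzyloxy)-3,7,8-trimethoxy-4H-chromen-4-one F10.
- F10 is zincated as in step 5 to bis[5-(benzyloxy)-3,7,8-trimethoxy-4-oxo-4H-chromen-2-yl]zinc F11 and coupled with 10 to 5-(benzyloxy)-2-(2,2-dimethyl-1,3-benzodioxol-4-yl)-3,7,8-trimethoxy-4H-chromen-4-one F12.
- Hydrogenolysis (H2, Pd/C, EtOAc) gives 2-(2,2-dimethyl-1,3-benzodioxol-4-yl)-5-hydroxy-3,7,8-trimethoxy-4H-chromen-4-one F13, and aqueous trifluoroacetic acid hydrolyses the ketal to 13.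

Further compounds
F1 | step 5 | 4-(tert-butyldimethylsilyloxy)-3,5,7,8-tetramethoxychromenylium triflate | COc1cc(OC)c2c(O[Si](C)(C)C(C)(C)C)c(OC)c[o+]c2c1OC.[O-]S(=O)(=O)C(F)(F)F
F2 | step 5 | (2,2-dimethyl-1,3-benzodioxol-4-yl)zinc chloride | Cl[Zn]c1cccc2c1OC(C)(C)O2
F3 | step 5 | racemic tert-butyl{[2-(2,2-dimethyl-1,3-benzodioxol-4-yl)-3,5,7,8-tetramethoxy-2H-chromen-4-yl]oxy}dimethylsilane | COC1=C(O[Si](C)(C)C(C)(C)C)c2c(OC)cc(OC)c(OC)c2OC1c1cccc2c1OC(C)(C)O2
F4 | step 2 | 1-(2-hydroxy-3,4,6-trimethoxyphenyl)ethan-1-one | CC(=O)c1c(OC)cc(OC)c(OC)c1O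
F5 | step 2 | (E)-3-(dimethylamino)-1-(2-hydroxy-3,4,6-trimethoxyphenyl)prop-2-en-1-one | CN(C)/C=C/C(=O)c1c(OC)cc(OC)c(OC)c1O
F6 | step 2 | 5,7,8-trimethoxy-4H-chromen-4-one | COc1cc(OC)c2c(=O)ccoc2c1OC
F7 | step 2 | racemic 2,3-epoxy-5,7,8-trimethoxychroman-4-one | COc1cc(OC)c2C(=O)C3OC3Oc2c1OC
F8 | step 2 | 3-hydroxy-5,7,8-trimethoxy-4H-chromen-4-one | COc1cc(OC)c2c(=O)c(O)coc2c1OC
F9 | step 6 | 5-hydroxy-3,7,8-trimethoxy-4H-chromen-4-one | COc1cc(O)c2c(=O)c(OC)coc2c1OC
F10 | step 6 | 5-(benzyloxy)-3,7,8-trimethoxy-4H-chromen-4-one | COc1cc(OCc3ccccc3)c2c(=O)c(OC)coc2c1OC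
F11 | step 6 | bis[5-(benzyloxy)-3,7,8-trimethoxy-4-oxo-4H-chromen-2-yl]zinc | COc1cc(OCc3ccccc3)c2c(=O)c(OC)c([Zn]c3oc4c(OC)c(OC)cc(OCc5ccccc5)c4c(=O)c3OC)oc2c1OC
F12 | step 6 | 5-(benzyloxy)-2-(2,2-dimethyl-1,3-benzodioxol-4-yl)-3,7,8-trimethoxy-4H-chromen-4-one | COc1cc(OCc3ccccc3)c2c(=O)c(OC)c(-c3cccc4c3OC(C)(C)O4)oc2c1OC
F13 | step 6 | 2-(2,2-dimethyl-1,3-benzodioxol-4-yl)-5-hydroxy-3,7,8-trimethoxy-4H-chromen-4-one | COc1cc(O)c2c(=O)c(OC)c(-c3cccc4c3OC(C)(C)O4)oc2c1OC
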